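Which of these flasks, alike but for temperature, holds the most product after 4.0 d, and how much does each hold?

in all of them: free catalyst 50 µM

|  | starting material | partner | protic impurity | temperature | remark | time |
|---|---|---|---|---|---|---|
| Sunday's | 0.15 M | 0.40 M | 2 mM | 35 °C | run made earlier |  |
| spring | 0.10 M | 0.400 M | 2.00 mM | 35 °C |  | 4.0 d |
| dawn | 0.10 M | 0.400 M | 2.00 mM | 60 °C |  | 4.0 d |
| noon | 0.10 M | 0.400 M | 2.00 mM | 10 °C |  | 4.0 d |
| midnight | 0.10 M | 0.400 M | 2.00 mM | 85 °C |  | 4.0 d |

Sunday's run (percent of the starting material charged)

| time / h | product / % |
|---|---|
| 3.00 | 9.3 |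
| 6.00 | 18.2 |
| 10.0 | 27.8 |
| 12.0 | 33.2 |
| 15.0 | 40.5 |
| 20.0 | 50.2 |

(each reading ± 0.3 percentage points)

- the numbers in the tables scatter with a standard deviation of 0.3 percentage points
- the earlier runs do not show what temperature does; that part of a forecast is a guess

- the flask with the highest amount of product, in percent of the starting material charged ("all alike" if they lie within 1.5 percentage points) (spring / dawn / noon / midnight / all alike)
- final product, as a percentage of the starting material charged, in spring
- final product, as a percentage of the starting material charged, in dawn
- final product, as a percentage of the starting material charged, in noon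
- final product, as a percentage of the starting material charged, in midnight

You have one earlier run to lean on, Sunday's, at 35 °C. The bench rule for it is the pseudo-first-order one: treat partner as constant, and starting material then loses the same fraction in equal times, with a rate constant k equal to the logarithm of one over the fraction left, divided by the time. Sunday's last reading gives k = 0.0349 h⁻¹, a half-life of 19.9 h. Over 4.0 d that leaves 3.51% of the starting material, so my own reckoning for spring is 96.5% product.

But the rule assumes that partner stays put, and the usual demand is about 10 equivalents, while spring has fewer, 4.00. So divide one rate by the other. Assume, as my own reckoning, that each starting material consumed takes one partner and each impurity takes one too. Leaving the impurity's share aside, the rate of partner loss over the rate of starting-material loss is then one at any speed, so time drops out of the final balance, and the impurity enters that balance as a fixed charge. Spring's charge then leaves 74.5% of its partner once starting material and impurity have both reacted, and this share is the partner margin, m. Partner falls by about a quarter, and starting material is the limiting reagent, with 3.98 usable equivalents. Sunday's run tests whether that fall matters: by its last reading partner was down 18.8%, yet k there is higher than the 0.0325 h⁻¹ of the first reading. So I keep the rule for spring. It has two weaknesses at 35 °C: k comes from a charge of 0.15 M but is applied to 0.10 M, a change the rule treats as harmless and Sunday's run cannot test, and 4.0 d is 4.80 times the last reading. Temperature stays a guess.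

The forecast gave 97% for spring, 97.5% for dawn, 37% for noon and 93% for midnight, and chose dawn: “Dawn is a marginal pick for most”.

The flasks give 98.9% in spring, 86.7% in dawn, 49.3% in noon and 46.3% in midnight, so the most stands in spring.

    partner + catalyst intermediate A ⇌ catalyst intermediate B (K = 3.80 M⁻¹, k = 61.0 M⁻¹ min⁻¹, Ea = 38.0 kJ mol⁻¹, ΔH = −12.0 kJ mol⁻¹)
    catalyst intermediate B ⇌ by-product + catalyst intermediate C (K = 3.20 M, k = 5.70 min⁻¹, Ea = 69.0 kJ mol⁻¹, ΔH = −36.0 kJ mol⁻¹)
    catalyst intermediate C ⇌ free catalyst + product (K = 0.430 M, k = 9.80 min⁻¹, Ea = 74.0 kJ mol⁻¹, ΔH = −27.0 kJ mol⁻¹)
    partner + protic impurity → quenched reagent (k = 0.290 M⁻¹ min⁻¹, Ea = 57.0 kJ mol⁻¹)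
    starting material + free catalyst ⇌ catalyst intermediate A (K = 8.70 M⁻¹, k = 81.0 M⁻¹ min⁻¹, Ea = 53.0 kJ mol⁻¹, ΔH = −35.0 kJ mol⁻¹)
    free catalyst → spent catalyst (k = 1.40 × 10⁻⁶ min⁻¹, Ea = 113 kJ mol⁻¹)
    (constants at 35 °C)

Has each flask come to rest? Reckoned at its own conversion, the margin gives spring 74.8% of its partner, and the flask holds 75%, still 74.7% after 40.0 d. Ten times the time adds 0.40 percentage points to spring, which reaches 99.3% with 0.725% of its starting material left. For midnight the same reckoning gives 87.9%, and that flask holds 88% of its partner beside 54% of its starting material, 5.65% of free catalyst and 91.0% of spent catalyst. Midnight's product stands at 46.3% after 4.00 d and at 46.3% after 40.0 d.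

(Readings and results come from a simulation with made-up constants; noise was put on by code.)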